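## Analysis of the target

The target is a depsidone. Ring A (C1–C6) and ring B (C1'–C6') are joined twice, by the ester C7(=O)–O–C1' and by the ether C5–O–C6', so that a seven-membered dioxepinone (ring C) lies between them. Ring B carries a fourth ring, a five-membered hydroxy lactone (lactol) spanning C4' and C5'. Ring A bears methyl (C1), hydroxyl (C3) and formyl (C4). Ring B has no hydrogen left: the fumaric half ester hangs on the C2' methylene, a hydroxyl sits on C3', the lactone carbonyl on C4' and the lactol carbon on C5'. The only stereocentre is the lactol carbon, (R). It is a hemiacetal that opens to the C5' aldehyde and the C4' acid, so its configuration is mobile in solution and can only be fixed last, in a solid. Sensitive groups are the aryl aldehyde, the lactol, the aryl ester of ring C, the benzylic fumarate (a Michael acceptor on a benzylic carbon next to a phenol) and two phenols. The difficulty lies in two crowded arenes, in placing the ester oxygen on C1' and the ether oxygen on C6' and not the reverse, and in bringing in the fumarate late. The strategy rests on ring A: C7, C6, C5, C4, C3, C2, C1 and the methyl are the eight carbons of a folded tetraketide with oxygen on C3 and C5 (an orsellinate), and its carboxyl C7 is esterified by the oxygen on C1'. Ring A and this ester bond can therefore be made together from an open chain and a ring B phenol.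

## Retrosynthetic reasoning

Target 36 is traced back to its crystalline ammonium salt 35 and to racemic 33. No skeletal bond is cut. The lactol centre is left to the end because any earlier setting would be lost by ring–chain tautomerism. The forward step has to make one diastereomeric salt with amine 34 crystallize while the lactol epimerizes in the mother liquor.

Racemate 33 is traced back to fully protected 32. Two methoxymethyl ethers (on the C3 and C3' oxygens) and two tert-butyl esters (C4' and the fumarate terminus) are chosen so that one acid treatment removes all four. The lactol needs no step of its own: it closes when the C4' acid is freed next to the C5' aldehyde.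

In 32 the ester bond between the C2' methylene oxygen and the fumaroyl group is cut, giving alcohol 30 and half ester 31. The cut is made here, late, because the fumarate would not survive phenoxide, carbonate or the magnesium-mediated formylation. At this stage no phenol is free, so acylation can only occur on the primary alcohol. Alcohol 30 comes from silyl ether 29.

Ring C of 29 is opened at the ether bond C5–O–C6' and not at the ester, because the ester is what the key step delivers. The precursor 28 carries fluorine on C6' and a free hydroxyl on C5. The forward reaction has to displace the fluorine with the C5 phenoxide. The ortho aldehyde on C5' supplies the activation, and the triisopropylsilyl ether was chosen over a smaller silyl group because fluoride is set free in this step.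

The C5' aldehyde of 28 is traced back to a vinyl group in 26, to be cleaved oxidatively. An acetal was not used: an acetal next to the tert-butyl ester would have to be made and removed through an oxocarbenium ion, which the ester carbonyl can capture with loss of the tert-butyl group. The vinyl group is inert to heat, carbonate and the formylation, and is unmasked without acid.

The C4 formyl group of 26 is cut off to give 25, and the C3 protecting group is removed to give depside 24. The order matters. With the C3 oxygen blocked, the only free phenol of 25 is on C5, and its only open ortho position is C4, so an ortho-specific formylation cannot go to C2. The para hydroxyl of the orsellinate (C3) is the one that is not hydrogen-bonded to the ester, so it can be protected selectively.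

Depside 24 is cut at two bonds, C7–O(C1') and C6–C1, which is the key disconnection. It leads to ring B phenol 12 and diketo-dioxinone 20, through acylketene 21, triketo ester 22 and aldol 23. Both the ring and the hindered ester come from an acyclic chain that needs no activation or protection. The forward reaction must capture 21 at the crowded C1' hydroxyl and then close C6 onto C1 without expelling the phenol.

Dioxinone 20 is cut at the C2–C3 bond to keto-dioxinone 16 and amide 17, and 16 at the corresponding bond to dioxinone 13 and acetyl chloride 14. Both are acylations of dienolates (15, 18) at their terminal carbon.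

Phenol 12 is traced back to its 4-methoxybenzyl ether 11, and the vinyl group of 11 is cut off to give 8. The C5' position of 8 carries the last ring hydrogen, flanked by the ester and fluorine, so metalation there is unambiguous. The 4-methoxybenzyl group is used because it can be removed oxidatively without touching the vinyl group.

The silyloxymethyl group of 8 is traced through alcohol 7 and aldehyde 6 to salicylaldehyde 5, and the formyl carbon of 5 is cut off to give 4. In 4 the free hydroxyl is the ester-chelated one, and its only open ortho position is the future C2'.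

Ether 4 comes from diol ester 3, where the ester differentiates the two hydroxyls, and 3 comes from acid 2. The carboxyl of 2 is cut off to give 4-fluororesorcinol 1. Carboxylation of 1 goes ortho to one hydroxyl and para to the other, which is the future C4'.

## Alternatives that were turned down

Alternative 1: Ring B is taken apart across C3'–C4' back to cyclobutenone A2, which would come from diisopropyl squarate A3 by two organolithium additions. In the forward key step, heating A2 opens the four-membered ring to a dienylketene, the ketene carbon (the later C3') closes onto the alkene carbon C4' in a 6π electrocyclization, and tautomerization gives hydroquinone A1. What speaks for it: each of the six substituents of ring B sits where the cyclobutenone put it, so no directing effect has to be trusted. On this point it is as strong as the chosen route, whose ring B steps each have only one open site. What speaks against it: A1 is only ring B. The diaryl ether to ring A and the C7 ester would still have to be made between two fully substituted rings. The C3' and C6' hydroxyls of A1 would have to be told apart. The isopropyl ether on C1' would need Lewis-acid cleavage next to an acetal and a tert-butyl ester. And A2 needs a lithiated acrylate bearing an acetal, a reagent prone to self-condensation. The chosen strategy offers a ring B made from a cheap arene by standard steps, and it forms ring A and the ester in one operation, which Alternative 1 does not address at all.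

Alternative 2: The lactone of ring C is cut at both bonds of C7, so that C7 comes from carbon monoxide A6 and the precursor is iodo diaryl ether A5 (iodine on C6, free hydroxyl on C1'). In the forward key step zerovalent palladium inserts into the C6–I bond, A6 inserts, and the C1' phenoxide captures the acylpalladium to close ring C and give depsidone A4. What speaks for it: it is more convergent than the chosen route. Its ring closure is a well-behaved carbonylative lactonization that avoids two problems of the chosen route, the ipso shift that threatens a depside under base and the weakly nucleophilic phenoxide of its ether closure. On the closure of ring C it is the stronger plan. What speaks against it: A5 needs an intermolecular ether bond between a hexasubstituted ring B and a pentasubstituted ring A, each carrying two ortho substituents at the coupling site. Ring A must be bought or built as an iodinated, formylated orcinol in several steps. Oxidative addition would occur at an iodide flanked by methyl and aryloxy. The chosen strategy makes ring A in the key step from a two-step dioxinone and forms the only intermolecular bond, the ester, with a small neutral ketene.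

Alternative 3: Ring B is cut at C6'–C5' and C3'–C4' into diene A8, a silyl ketene acetal carried on a seven-membered enol lactone that already holds ring A and ring C, and acetylenic ester A9. In the forward key step a [4+2] cycloaddition joins the two, and elimination of the methoxy group from the adduct aromatizes ring B to give A7 with a free C3' phenol. What speaks for it: it sets four of the six ring B substituents in one step and is the most convergent way to the hexasubstituted ring, so in step economy on ring B it is stronger. What speaks against it: A8 combines an enol ester, an enol ether and a silyl ketene acetal in a strained ring and has no evident preparation. Both diene termini carry oxygen, so the orientation of the addition to A9 is not secured. The heat needed for a tetrasubstituted diene endangers the enol lactone. The chosen strategy uses only isolable intermediates and concentrates its uncertainty in one step with close precedent.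

Key step: step 12

Assumption 1: the lactol carbon of 33 and 36 interconverts through the open C5' aldehyde/C4' acid form, so the (R) configuration is defined for the crystalline solid and is expected to erode slowly in solution.

Assumption 2: the enantiomer of amine 34 is taken to be the one whose salt with the (R)-lactol is the less soluble diastereomer.

## Steps

Step 1
Reactants: 1 4-fluororesorcinol
Product: 2 5-fluoro-2,4-dihydroxybenzoic acid
Conditions: KHCO3, CO2 (1 atm), H2O, 100 °C; then aq. HCl
Reagents that add atoms: carbon dioxide, O=C=O
Why: Kolbe–Schmitt carboxylation of a resorcinol in aqueous hydrogen carbonate goes ortho to one hydroxyl and para to the other, as with resorcinol itself; the position between the hydroxyls is the slower one and the fluorinated carbon is blocked.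

Step 2
Reactants: 2 5-fluoro-2,4-dihydroxybenzoic acid
Product: 3 tert-butyl 5-fluoro-2,4-dihydroxybenzoate
Conditions: Me2NCH(Ot-Bu)2, PhMe, 80 °C
Reagents that add atoms: N,N-dimethylformamide di-tert-butyl acetal, CN(C)C(OC(C)(C)C)OC(C)(C)C
Why: tert-Butyl esterification with a formamide acetal: only the carboxylic acid is acidic enough to protonate the reagent, and the carboxylate then takes the tert-butyl group, so the phenols should stay free.

Step 3
Reactants: 3 tert-butyl 5-fluoro-2,4-dihydroxybenzoate
Product: 4 tert-butyl 5-fluoro-2-hydroxy-4-[(4-methoxybenzyl)oxy]benzoate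
Conditions: 4-MeOC6H4CH2Cl (1.05 equiv), K2CO3, KI (cat.), DMF, rt
Reagents that add atoms: 4-methoxybenzyl chloride, COc1ccc(CCl)cc1
Why: Williamson ether synthesis; the 2-hydroxyl is held in a hydrogen bond to the ester carbonyl, while the 4-hydroxyl (para to the ester, ortho to fluorine) is free and more acidic, so one equivalent of halide should alkylate O4 alone.

Step 4
Reactants: 4 tert-butyl 5-fluoro-2-hydroxy-4-[(4-methoxybenzyl)oxy]benzoate
Product: 5 tert-butyl 5-fluoro-3-formyl-2-hydroxy-4-[(4-methoxybenzyl)oxy]benzoate
Conditions: MgCl2, Et3N, (CH2O)n, MeCN, 80 °C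
Reagents that add atoms: formaldehyde (as paraformaldehyde), C=O
Why: Magnesium-mediated ortho-formylation of a phenol (Casnati–Skattebøl): the magnesium phenoxide delivers formaldehyde to its ortho carbon and a second formaldehyde takes up hydride. The reaction is ortho-specific, and C3 is the only open position ortho to the one free hydroxyl.

Step 5
Reactants: 5 tert-butyl 5-fluoro-3-formyl-2-hydroxy-4-[(4-methoxybenzyl)oxy]benzoate
Product: 6 tert-butyl 5-fluoro-3-formyl-2-(methoxymethoxy)-4-[(4-methoxybenzyl)oxy]benzoate
Conditions: MeOCH2Cl, K2CO3, DMF, 0 °C → rt
Reagents that add atoms: chloromethyl methyl ether, COCCl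
Why: O-Alkylation of the phenoxide with a highly reactive α-chloro ether; the chelated, flanked phenol is slow with ordinary halides but should react with this one, and the aldehyde has no α-hydrogen to interfere.

Step 6
Reactants: 6 tert-butyl 5-fluoro-3-formyl-2-(methoxymethoxy)-4-[(4-methoxybenzyl)oxy]benzoate
Product: 7 tert-butyl 5-fluoro-3-(hydroxymethyl)-2-(methoxymethoxy)-4-[(4-methoxybenzyl)oxy]benzoate
Conditions: NaBH4, THF/MeOH, 0 °C
Reagents that add atoms: none
Why: Borohydride reduction of the aldehyde; the tert-butyl ester is not reduced, and it is meta to the new alkoxide, so no lactone can form.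

Step 7
Reactants: 7 tert-butyl 5-fluoro-3-(hydroxymethyl)-2-(methoxymethoxy)-4-[(4-methoxybenzyl)oxy]benzoate
Product: 8 tert-butyl 5-fluoro-2-(methoxymethoxy)-4-[(4-methoxybenzyl)oxy]-3-{[(triisopropylsilyl)oxy]methyl}benzoate
Conditions: i-Pr3SiCl, imidazole, DMF, rt
Reagents that add atoms: chlorotriisopropylsilane, CC(C)[Si](Cl)(C(C)C)C(C)C
Why: Silylation of the primary alcohol via the N-silylimidazolium; the triisopropylsilyl ether is chosen for its resistance to fluoride and base in the later ring closure.

Step 8
Reactants: 8 tert-butyl 5-fluoro-2-(methoxymethoxy)-4-[(4-methoxybenzyl)oxy]-3-{[(triisopropylsilyl)oxy]methyl}benzoate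
Product: 11 tert-butyl 6-ethenyl-5-fluoro-2-(methoxymethoxy)-4-[(4-methoxybenzyl)oxy]-3-{[(triisopropylsilyl)oxy]methyl}benzoate, via arylmagnesium chloride 9 (not isolated), via arylzinc chloride 10 (not isolated)
Conditions: TMPMgCl·LiCl, THF, 0 °C; ZnCl2, 0 °C → rt; CH2=CHBr, Pd(OAc)2 (cat.), SPhos (cat.), 40 °C
Reagents that add atoms: vinyl bromide, C=CBr
Why: Directed magnesiation with the Knochel–Hauser base, then Negishi coupling: the only hydrogen left on the ring lies between the ester and fluorine and is the most acidic aryl C–H, and the tert-butyl ester tolerates the magnesium amide. Transmetalation to zinc and coupling at zerovalent palladium formed in the flask should put the vinyl group on that carbon (the later C5').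

Step 9
Reactants: 11 tert-butyl 6-ethenyl-5-fluoro-2-(methoxymethoxy)-4-[(4-methoxybenzyl)oxy]-3-{[(triisopropylsilyl)oxy]methyl}benzoate
Product: 12 tert-butyl 6-ethenyl-5-fluoro-4-hydroxy-2-(methoxymethoxy)-3-{[(triisopropylsilyl)oxy]methyl}benzoate (ring B phenol: C1' OH, C2' CH2OSi(i-Pr)3, C3' OCH2OMe, C4' CO2t-Bu, C5' vinyl, C6' F)
Conditions: DDQ, CH2Cl2/pH 7 buffer, 0 °C → rt
Reagents that add atoms: none
Why: Oxidative removal of a 4-methoxybenzyl ether (hydride abstraction from the anisyl methylene, then hydrolysis of the oxocarbenium ion); the silyl ether, the methoxymethyl ether, the ester and the electron-poor, twisted styrene should not be oxidized under buffered conditions.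

Step 10
Reactants: 13 2,2,6-trimethyl-1,3-dioxin-4-one; 14 acetyl chloride
Product: 16 2,2-dimethyl-6-(2-oxopropyl)-1,3-dioxin-4-one, via lithium dienolate 15 (not isolated)
Conditions: 13 (2 equiv), LiN(SiMe3)2, THF, −78 °C; 14 (1 equiv), −78 °C; aq. NH4Cl
Reagents that add atoms: none
Why: C-Acylation of a vinylogous ester dienolate at its terminal (γ) carbon; the dienolate is used in twofold amount because the more acidic product is deprotonated by a second equivalent, which is recovered as 13.

Step 11
Reactants: 16 2,2-dimethyl-6-(2-oxopropyl)-1,3-dioxin-4-one; 17 N-methoxy-N-methylacetamide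
Product: 20 2,2-dimethyl-6-(2,4-dioxopentyl)-1,3-dioxin-4-one, via dilithium dianion 18 (not isolated), via tetrahedral adduct 19 (not isolated)
Conditions: LiN(i-Pr)2 (2.1 equiv), THF, −78 °C; 17, −78 → −20 °C; cold aq. HCl to pH 3
Reagents that add atoms: none
Why: Claisen-type acylation of a 1,3-dicarbonyl dianion at its terminal carbon (Harris–Hauser regiochemistry) with a Weinreb amide; the chelated adduct holds until the quench, so the diketone cannot be acylated twice. The product is used at once because base or silica would aromatize it.

Step 12
Reactants: 12 tert-butyl 6-ethenyl-5-fluoro-4-hydroxy-2-(methoxymethoxy)-3-{[(triisopropylsilyl)oxy]methyl}benzoate; 20 2,2-dimethyl-6-(2,4-dioxopentyl)-1,3-dioxin-4-one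
Product: 24 4-(tert-butoxycarbonyl)-5-ethenyl-6-fluoro-3-(methoxymethoxy)-2-{[(triisopropylsilyl)oxy]methyl}phenyl 2,4-dihydroxy-6-methylbenzoate, via acylketene 21 (not isolated), via aryl triketo ester 22 (not isolated), via cyclic aldol 23 (not isolated)
Conditions: 12, PhMe, 110 °C, slow addition of 20 (2.5 equiv); cool; Cs2CO3, THF, 0 °C → rt; then AcOH, rt
Reagents that add atoms: none
Why: On heating, 20 undergoes retro-[4+2] cleavage with loss of its ketal carbonyl component to give acylketene 21, a neutral and sterically slim acylating agent, and the C1' hydroxyl of 12 adds to it with proton transfer, the known way in which dioxinones acetoacetylate alcohols and phenols, forming bond C7–O (22). Carbonate then forms the C6 enolate of 22, which attacks the C1 methyl ketone in a six-membered aldol closure (6-enolendo-exo-trig, bond C6–C1, aldol 23); dehydration across C1–C2 and enolization of the C3 and C5 carbonyls aromatize ring A, and acetic acid completes the dehydration. The closest known reaction is the thermolysis of diketo-dioxinones in the presence of alcohols followed by carbonate-induced aromatization to resorcylate esters. No stereocentre is made, and the two of 23 vanish on aromatization. The step needs chemoselectivity at three points: capture of 21 by the phenol before its own C3 enol closes onto the ketene carbon to a pyranone; carbon attack of C6 on C1 instead of oxygen or C2 attack on C7, which would expel the phenol; and survival of the active aryl ester. Slow addition of 20 to hot, concentrated 12 keeps the phenol in excess over the ketene; the two ortho substituents of ring B (silyloxymethyl and fluorine) shield C7 while the methyl ketone C1 is open; and an aprotic medium without alkoxide gives the phenoxide no competitor to be exchanged for. The C1' hydroxyl is the only hydroxyl of 12, so there is no question of site among oxygens.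

Step 13
Reactants: 24 4-(tert-butoxycarbonyl)-5-ethenyl-6-fluoro-3-(methoxymethoxy)-2-{[(triisopropylsilyl)oxy]methyl}phenyl 2,4-dihydroxy-6-methylbenzoate
Product: 25 4-(tert-butoxycarbonyl)-5-ethenyl-6-fluoro-3-(methoxymethoxy)-2-{[(triisopropylsilyl)oxy]methyl}phenyl 2-hydroxy-4-(methoxymethoxy)-6-methylbenzoate
Conditions: MeOCH2Cl (1.1 equiv), i-Pr2NEt, CH2Cl2, 0 °C
Reagents that add atoms: chloromethyl methyl ether, COCCl
Why: Selective O-alkylation of a resorcylate: the C5 hydroxyl is locked in a hydrogen bond to the ester carbonyl, while the C3 hydroxyl (para to the ester) is free and more acidic and should react alone with a weak amine base.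

Step 14
Reactants: 25 4-(tert-butoxycarbonyl)-5-ethenyl-6-fluoro-3-(methoxymethoxy)-2-{[(triisopropylsilyl)oxy]methyl}phenyl 2-hydroxy-4-(methoxymethoxy)-6-methylbenzoate
Product: 26 4-(tert-butoxycarbonyl)-5-ethenyl-6-fluoro-3-(methoxymethoxy)-2-{[(triisopropylsilyl)oxy]methyl}phenyl 3-formyl-2-hydroxy-4-(methoxymethoxy)-6-methylbenzoate
Conditions: MgCl2, Et3N, (CH2O)n, THF, 65 °C
Reagents that add atoms: formaldehyde (as paraformaldehyde), C=O
Why: Magnesium-mediated ortho-formylation (Casnati–Skattebøl), the same reaction type as step 4: the only free phenol is on C5, and its only open ortho position is C4 (C6 carries the ester), so the formyl group cannot go to C2. The vinyl group, ethers and esters are inert to the amine and magnesium salt.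

Step 15
Reactants: 26 4-(tert-butoxycarbonyl)-5-ethenyl-6-fluoro-3-(methoxymethoxy)-2-{[(triisopropylsilyl)oxy]methyl}phenyl 3-formyl-2-hydroxy-4-(methoxymethoxy)-6-methylbenzoate
Product: 28 4-(tert-butoxycarbonyl)-6-fluoro-5-formyl-3-(methoxymethoxy)-2-{[(triisopropylsilyl)oxy]methyl}phenyl 3-formyl-2-hydroxy-4-(methoxymethoxy)-6-methylbenzoate, via ozonide 27 (not isolated)
Conditions: O3, CH2Cl2, −78 °C, to first persistence of ozone; PPh3, −78 °C → rt
Reagents that add atoms: ozone, [O-][O+]=O
Why: Ozonolysis with reductive work-up; the terminal alkene is far more reactive toward ozone than the acceptor-substituted arenes. No acid is involved, so the aldehyde appears next to the tert-butyl ester without the ester being lost.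

Step 16
Reactants: 28 4-(tert-butoxycarbonyl)-6-fluoro-5-formyl-3-(methoxymethoxy)-2-{[(triisopropylsilyl)oxy]methyl}phenyl 3-formyl-2-hydroxy-4-(methoxymethoxy)-6-methylbenzoate
Product: 29 tert-butyl 4,6-diformyl-3,8-bis(methoxymethoxy)-1-methyl-11-oxo-9-{[(triisopropylsilyl)oxy]methyl}-11H-dibenzo[b,e][1,4]dioxepine-7-carboxylate (depsidone: ester C7–O–C1', ether C5–O–C6')
Conditions: K2CO3, 4 Å molecular sieves, DMSO (0.01 M), 60 °C
Reagents that add atoms: none
Why: Intramolecular nucleophilic aromatic substitution by addition–elimination: the C5 phenoxide adds to C6', the charge of the Meisenheimer adduct is taken up by the coplanar C5' aldehyde, and fluoride leaves, closing the seven-membered ring C. The competing ipso attack at C1' (Smiles shift) is activated only by the C4' ester, which is twisted out of conjugation between its two ortho neighbours, and should stay slow at this temperature; high dilution suppresses intermolecular ether formation.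

Step 17
Reactants: 29 tert-butyl 4,6-diformyl-3,8-bis(methoxymethoxy)-1-methyl-11-oxo-9-{[(triisopropylsilyl)oxy]methyl}-11H-dibenzo[b,e][1,4]dioxepine-7-carboxylate
Product: 30 tert-butyl 4,6-diformyl-9-(hydroxymethyl)-3,8-bis(methoxymethoxy)-1-methyl-11-oxo-11H-dibenzo[b,e][1,4]dioxepine-7-carboxylate
Conditions: HF·pyridine, THF/pyridine, 0 °C → rt
Reagents that add atoms: none
Why: Fluoride-induced desilylation under buffered, weakly acidic conditions that leave the aryl lactone, the acetal-type ethers and the tert-butyl ester alone; a basic fluoride source is avoided because of the lactone.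

Step 18
Reactants: 30 tert-butyl 4,6-diformyl-9-(hydroxymethyl)-3,8-bis(methoxymethoxy)-1-methyl-11-oxo-11H-dibenzo[b,e][1,4]dioxepine-7-carboxylate; 31 (E)-4-tert-butoxy-4-oxobut-2-enoic acid (mono-tert-butyl fumarate)
Product: 32 tert-butyl {[7-(tert-butoxycarbonyl)-4,6-diformyl-3,8-bis(methoxymethoxy)-1-methyl-11-oxo-11H-dibenzo[b,e][1,4]dioxepin-9-yl]methyl} (E)-but-2-enedioate
Conditions: EDC·HCl, DMAP (cat.), CH2Cl2, 0 °C → rt
Reagents that add atoms: none
Why: Steglich esterification; the primary benzylic alcohol is the only hydroxyl in 30, so the acylpyridinium can react nowhere else, and the mild conditions keep the E double bond.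

Step 19
Reactants: 32 tert-butyl {[7-(tert-butoxycarbonyl)-4,6-diformyl-3,8-bis(methoxymethoxy)-1-methyl-11-oxo-11H-dibenzo[b,e][1,4]dioxepin-9-yl]methyl} (E)-but-2-enedioate
Product: 33 racemic target: depsidone with C1 methyl, C3 OH, C4 CHO; C2' CH2O–CO–CH=CH–CO2H (E), C3' OH, C4'/C5' hydroxy lactone, both configurations at the lactol carbon
Conditions: CF3CO2H/CH2Cl2 (1:3), H2O (5 equiv), 0 °C → rt, dilute
Reagents that add atoms: none
Why: Acidolysis: both tert-butyl esters lose isobutene and both methoxymethyl ethers are hydrolysed. The freed C4' acid adds to the neighbouring C5' aldehyde to give the five-membered lactol, formed as the racemate because nothing distinguishes the two faces of the aldehyde. Water and dilution keep the methoxymethyl cation from attacking C2 of ring A.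

Step 20
Reactants: 33 racemic target; 34 N,N-dimethyl-1-phenylethylamine
Product: 35 N,N-dimethyl-1-phenylethylammonium salt of the (R)-lactol (carboxylate of the fumaric half ester)
Conditions: 34 (1.05 equiv, the enantiomer found in a two-run screen to crystallize the (R)-lactol), MeCN/EtOAc, 40 °C → 5 °C, seeded slurry aged until the liquor is depleted; filtration
Reagents that add atoms: none
Why: Crystallization-induced asymmetric transformation of a diastereomeric salt: the amine is tertiary, so it cannot condense with the aldehydes and forms the salt at the fumaric acid. The lactol epimerizes in solution through the open formyl carboxylate, helped by the small excess of base, while the less soluble salt leaves the equilibrium, so the whole material should end as the (R)-lactol salt; the controlling element is the lattice of the salt with the amine.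

Step 21
Reactants: 35 N,N-dimethyl-1-phenylethylammonium salt of the (R)-lactol
Product: 36 target CNP0379578.1, the free acid with (R) configuration at the lactol carbon
Conditions: cold 0.5 M aq. HCl/EtOAc, 0 °C, brief; dry; evaporate below 10 °C
Reagents that add atoms: none
Why: Proton transfer from the mineral acid frees the carboxylic acid and takes the amine into water; cold, acidic and brief handling keeps the ring–chain tautomerism of the lactol slow, so the configuration fixed in the crystal should be carried into 36.

## Compound list

1 | 4-fluororesorcinol | Oc1ccc(F)c(O)c1 | starting material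
2 | 5-fluoro-2,4-dihydroxybenzoic acid | OC(=O)c1cc(F)c(O)cc1O | intermediate
3 | tert-butyl 5-fluoro-2,4-dihydroxybenzoate | CC(C)(C)OC(=O)c1cc(F)c(O)cc1O | intermediate
4 | tert-butyl 5-fluoro-2-hydroxy-4-[(4-methoxybenzyl)oxy]benzoate | CC(C)(C)OC(=O)c1cc(F)c(OCc2ccc(OC)cc2)cc1O | intermediate
5 | tert-butyl 5-fluoro-3-formyl-2-hydroxy-4-[(4-methoxybenzyl)oxy]benzoate | CC(C)(C)OC(=O)c1cc(F)c(OCc2ccc(OC)cc2)c(C=O)c1O | intermediate
6 | tert-butyl 5-fluoro-3-formyl-2-(methoxymethoxy)-4-[(4-methoxybenzyl)oxy]benzoate | CC(C)(C)OC(=O)c1cc(F)c(OCc2ccc(OC)cc2)c(C=O)c1OCOC | intermediate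
7 | tert-butyl 5-fluoro-3-(hydroxymethyl)-2-(methoxymethoxy)-4-[(4-methoxybenzyl)oxy]benzoate | CC(C)(C)OC(=O)c1cc(F)c(OCc2ccc(OC)cc2)c(CO)c1OCOC | intermediate
8 | tert-butyl 5-fluoro-2-(methoxymethoxy)-4-[(4-methoxybenzyl)oxy]-3-{[(triisopropylsilyl)oxy]methyl}benzoate | CC(C)(C)OC(=O)c1cc(F)c(OCc2ccc(OC)cc2)c(CO[Si](C(C)C)(C(C)C)C(C)C)c1OCOC | intermediate
9 | arylmagnesium chloride of 8 (magnesium between ester and fluorine) | CC(C)(C)OC(=O)c1c([Mg]Cl)c(F)c(OCc2ccc(OC)cc2)c(CO[Si](C(C)C)(C(C)C)C(C)C)c1OCOC | intermediate (not isolated)
10 | arylzinc chloride of 8 | CC(C)(C)OC(=O)c1c([Zn]Cl)c(F)c(OCc2ccc(OC)cc2)c(CO[Si](C(C)C)(C(C)C)C(C)C)c1OCOC | intermediate (not isolated)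
11 | tert-butyl 6-ethenyl-5-fluoro-2-(methoxymethoxy)-4-[(4-methoxybenzyl)oxy]-3-{[(triisopropylsilyl)oxy]methyl}benzoate | CC(C)(C)OC(=O)c1c(C=C)c(F)c(OCc2ccc(OC)cc2)c(CO[Si](C(C)C)(C(C)C)C(C)C)c1OCOC | intermediate
12 | tert-butyl 6-ethenyl-5-fluoro-4-hydroxy-2-(methoxymethoxy)-3-{[(triisopropylsilyl)oxy]methyl}benzoate (ring B phenol) | CC(C)(C)OC(=O)c1c(C=C)c(F)c(O)c(CO[Si](C(C)C)(C(C)C)C(C)C)c1OCOC | intermediate
13 | 2,2,6-trimethyl-1,3-dioxin-4-one | CC1=CC(=O)OC(C)(C)O1 | starting material
14 | acetyl chloride | CC(Cl)=O | starting material
15 | lithium dienolate of 13 | C=C1C=C(O[Li])OC(C)(C)O1 | intermediate (not isolated)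
16 | 2,2-dimethyl-6-(2-oxopropyl)-1,3-dioxin-4-one | CC(=O)CC1=CC(=O)OC(C)(C)O1 | intermediate
17 | N-methoxy-N-methylacetamide | CC(=O)N(C)OC | starting material
18 | dilithium dianion of 16 | C=C(O[Li])C=C1C=C(O[Li])OC(C)(C)O1 | intermediate (not isolated)
19 | tetrahedral adduct of 18 and 17 (dilithium salt) | CON(C)C(C)(O[Li])CC(O[Li])=CC1=CC(=O)OC(C)(C)O1 | intermediate (not isolated)
20 | 2,2-dimethyl-6-(2,4-dioxopentyl)-1,3-dioxin-4-one | CC(=O)CC(=O)CC(=O)CC1=CC(=O)OC(C)(C)O1 | intermediate
21 | acylketene, 3,5,7-trioxooct-1-en-1-one | CC(=O)CC(=O)CC(=O)C=C=O | intermediate (not isolated)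
22 | aryl 3,5,7-trioxooctanoate (aryl = ring B of 12) | CC(=O)CC(=O)CC(=O)CC(=O)Oc1c(CO[Si](C(C)C)(C(C)C)C(C)C)c(OCOC)c(C(=O)OC(C)(C)C)c(C=C)c1F | intermediate (not isolated)
23 | cyclic aldol, aryl 2-hydroxy-2-methyl-4,6-dioxocyclohexane-1-carboxylate (mixture of stereoisomers) | CC1(O)CC(=O)CC(=O)C1C(=O)Oc1c(CO[Si](C(C)C)(C(C)C)C(C)C)c(OCOC)c(C(=O)OC(C)(C)C)c(C=C)c1F | intermediate (not isolated)
24 | 4-(tert-butoxycarbonyl)-5-ethenyl-6-fluoro-3-(methoxymethoxy)-2-{[(triisopropylsilyl)oxy]methyl}phenyl 2,4-dihydroxy-6-methylbenzoate (depside) | Cc1cc(O)cc(O)c1C(=O)Oc1c(CO[Si](C(C)C)(C(C)C)C(C)C)c(OCOC)c(C(=O)OC(C)(C)C)c(C=C)c1F | intermediate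
25 | same aryl 2-hydroxy-4-(methoxymethoxy)-6-methylbenzoate | Cc1cc(OCOC)cc(O)c1C(=O)Oc1c(CO[Si](C(C)C)(C(C)C)C(C)C)c(OCOC)c(C(=O)OC(C)(C)C)c(C=C)c1F | intermediate
26 | same aryl 3-formyl-2-hydroxy-4-(methoxymethoxy)-6-methylbenzoate | Cc1cc(OCOC)c(C=O)c(O)c1C(=O)Oc1c(CO[Si](C(C)C)(C(C)C)C(C)C)c(OCOC)c(C(=O)OC(C)(C)C)c(C=C)c1F | intermediate
27 | ozonide of 26 (1,2,4-trioxolan-3-yl on C5', racemic) | Cc1cc(OCOC)c(C=O)c(O)c1C(=O)Oc1c(CO[Si](C(C)C)(C(C)C)C(C)C)c(OCOC)c(C(=O)OC(C)(C)C)c(C2OCOO2)c1F | intermediate (not isolated)
28 | 4-(tert-butoxycarbonyl)-6-fluoro-5-formyl-3-(methoxymethoxy)-2-{[(triisopropylsilyl)oxy]methyl}phenyl 3-formyl-2-hydroxy-4-(methoxymethoxy)-6-methylbenzoate | Cc1cc(OCOC)c(C=O)c(O)c1C(=O)Oc1c(CO[Si](C(C)C)(C(C)C)C(C)C)c(OCOC)c(C(=O)OC(C)(C)C)c(C=O)c1F | intermediate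
29 | tert-butyl 4,6-diformyl-3,8-bis(methoxymethoxy)-1-methyl-11-oxo-9-{[(triisopropylsilyl)oxy]methyl}-11H-dibenzo[b,e][1,4]dioxepine-7-carboxylate | Cc1cc(OCOC)c(C=O)c2c1C(=O)Oc1c(CO[Si](C(C)C)(C(C)C)C(C)C)c(OCOC)c(C(=O)OC(C)(C)C)c(C=O)c1O2 | intermediate
30 | tert-butyl 4,6-diformyl-9-(hydroxymethyl)-3,8-bis(methoxymethoxy)-1-methyl-11-oxo-11H-dibenzo[b,e][1,4]dioxepine-7-carboxylate | Cc1cc(OCOC)c(C=O)c2c1C(=O)Oc1c(CO)c(OCOC)c(C(=O)OC(C)(C)C)c(C=O)c1O2 | intermediate
31 | (E)-4-tert-butoxy-4-oxobut-2-enoic acid (mono-tert-butyl fumarate) | CC(C)(C)OC(=O)/C=C/C(=O)O | starting material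
32 | tert-butyl {[7-(tert-butoxycarbonyl)-4,6-diformyl-3,8-bis(methoxymethoxy)-1-methyl-11-oxo-11H-dibenzo[b,e][1,4]dioxepin-9-yl]methyl} (E)-but-2-enedioate | Cc1cc(OCOC)c(C=O)c2c1C(=O)Oc1c(COC(=O)/C=C/C(=O)OC(C)(C)C)c(OCOC)c(C(=O)OC(C)(C)C)c(C=O)c1O2 | intermediate
33 | racemic target (both configurations at the lactol carbon) | Cc1cc(O)c(C=O)c2c1C(=O)Oc1c(COC(=O)/C=C/C(=O)O)c(O)c3c(c1O2)C(O)OC3=O | intermediate
34 | N,N-dimethyl-1-phenylethylamine (one enantiomer; the SMILES of 34 and 35 omit the configuration of the amine) | CC(N(C)C)c1ccccc1 | starting material
35 | N,N-dimethyl-1-phenylethylammonium salt of the (R)-lactol | Cc1cc(O)c(C=O)c2c1C(=O)Oc1c(COC(=O)/C=C/C(=O)[O-])c(O)c3c(c1O2)[C@H](O)OC3=O.CC([NH+](C)C)c1ccccc1 | intermediate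
36 | CNP0379578.1: depsidone with C1 methyl, C3 OH, C4 CHO, C2' CH2O–CO–CH=CH–CO2H (E), C3' OH and the C4'/C5' hydroxy lactone, (R) at the lactol carbon | Cc1cc(O)c(C=O)c2c1C(=O)Oc1c(COC(=O)/C=C/C(=O)O)c(O)c3c(c1O2)[C@H](O)OC3=O | target

## Step count and least certain steps

Total step count: 21. Longest linear sequence: 19 steps (steps 1–9 and 12–21). The dioxinone branch (steps 10 and 11) joins at step 12.

**Step 12 (key step).** Three processes can drain material.
- The acylketene may close on its own C3 enol to a pyranone faster than the doubly ortho-substituted, fairly acidic phenol captures it.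
- The aryl β-keto ester may revert to ketene and phenol on prolonged heating, because the phenoxide is a good leaving group.
- Under base, oxygen or C2 attack on C7, or E1cB loss of the phenoxide, may compete with the aldol closure.

Fallback: form ring A first and the ester second. Starting from 20, triethylamine in dichloromethane should aromatize the chain with the dioxinone intact to give 7-hydroxy-2,2,5-trimethyl-1,3-benzodioxin-4-one F1. Selective alkylation with chloromethyl methyl ether and a hindered amine should give 7-(methoxymethoxy)-2,2,5-trimethyl-1,3-benzodioxin-4-one F2. Irradiation of F2 near 300 nm in the presence of phenol 12 should expel acetone to an ortho-quinone ketene, which the phenol captures (photochemical acylation with benzodioxinones). The product is 25, where the route is rejoined with step 13 saved.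

**Step 16.** The C5 phenoxide is stabilized by both the C4 aldehyde and the C7 ester and is a weak nucleophile, so the fluorine displacement may be sluggish. At higher temperature the phenoxide may attack C1' instead (Smiles shift to a diaryl ether acid), and fluoride may attack the silyl ether before ring C is closed. Fallback: deactivate C1' and cyclize as the carboxylate. Starting from 28, catalytic toluenesulfonic acid in wet acetonitrile should let the C5' aldehyde assist loss of isobutene from the neighbouring ester to give the hydroxy lactone depside F3. In K2CO3/DMSO, F3 opens to the formyl carboxylate, whose carboxylate no longer stabilizes charge at C1' while the aldehyde still activates C6'. Closure should give the depsidone hydroxy lactone F4. O-tert-Butyl-N,N'-diisopropylisourea then re-forms the open tert-butyl ester, which is 29.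

**Step 14.** The directing phenol is chelated to the ester and deactivated, so formylation may be slow. The methoxide formed from the second formaldehyde may also cleave the aryl ester by transesterification during long heating. Fallback: formylate before the C3 oxygen is protected. Starting from 24, the same magnesium-mediated formylation should run faster through the free C3 hydroxyl. It should prefer C4, the carbon between the two oxygens, as orsellinate esters do, and give the 3-formyl-2,4-dihydroxy depside F5. The chelated C5 hydroxyl, now flanked by two carbonyls, is left untouched by one equivalent of chloromethyl methyl ether and amine, which converts F5 to 26. This order gives up the forced regiochemistry and depends on the preference for C4 over C2.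

**Steps 20 and 21.** The salt may fail to crystallize as one diastereomer (oil, solid solution or both salts). The amine may slowly open the lactone or expel the fumarate from the benzylic carbon. The configuration may erode when the acid is freed. Fallback: separate the enantiomers of 33 by chromatography on an immobilized polysaccharide chiral phase with a cold, acidified eluent, where ring–chain tautomerism is slow. The (S) fraction is racemized with a trace of tertiary amine and recycled. This gives 36 directly and makes no new compound.

## Further compounds

F1 | step 12 | 7-hydroxy-2,2,5-trimethyl-1,3-benzodioxin-4-one | CC1(C)OC(=O)c2c(C)cc(O)cc2O1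
F2 | step 12 | 7-(methoxymethoxy)-2,2,5-trimethyl-1,3-benzodioxin-4-one | CC1(C)OC(=O)c2c(C)cc(OCOC)cc2O1
F3 | step 16 | hydroxy lactone depside: 28 with the C4' ester and C5' aldehyde closed to the lactol, tert-butyl group lost (racemic at the lactol carbon) | Cc1cc(OCOC)c(C=O)c(O)c1C(=O)Oc1c(CO[Si](C(C)C)(C(C)C)C(C)C)c(OCOC)c2C(=O)OC(O)c2c1F
F4 | step 16 | depsidone hydroxy lactone with C3 and C3' methoxymethyl ethers and C2' silyloxymethyl group (racemic at the lactol carbon) | Cc1cc(OCOC)c(C=O)c2c1C(=O)Oc1c(CO[Si](C(C)C)(C(C)C)C(C)C)c(OCOC)c3c(c1O2)C(O)OC3=O
F5 | step 14 | 4-(tert-butoxycarbonyl)-5-ethenyl-6-fluoro-3-(methoxymethoxy)-2-{[(triisopropylsilyl)oxy]methyl}phenyl 3-formyl-2,4-dihydroxy-6-methylbenzoate | Cc1cc(O)c(C=O)c(O)c1C(=O)Oc1c(CO[Si](C(C)C)(C(C)C)C(C)C)c(OCOC)c(C(=O)OC(C)(C)C)c(C=C)c1F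
F0 | step 20 | none | none
A1 | alternative 1 | ring B hydroquinone: C1' isopropyl ether, C2' methoxymethoxymethyl, C3' and C6' hydroxyl, C4' tert-butyl ester, C5' diethyl acetal | Oc1c(COCOC)c(OC(C)C)c(O)c(C(OCC)OCC)c1C(=O)OC(C)(C)C
A2 | alternative 1 | 4-hydroxy-3-isopropoxy-2-(methoxymethoxymethyl)-4-[3-tert-butoxy-1-(diethoxymethyl)-3-oxoprop-1-enyl]cyclobut-2-enone | O=C1C(COCOC)=C(OC(C)C)C1(O)C(=CC(=O)OC(C)(C)C)C(OCC)OCC
A3 | alternative 1 | diisopropyl squarate | CC(C)OC1=C(OC(C)C)C(=O)C1=O
A4 | alternative 2 | protected depsidone: C3 and C3' methoxymethyl ethers, C4 formyl, C2' tert-butyldimethylsilyloxymethyl, C4' tert-butyl ester, C5' dimethyl acetal | Cc1cc(OCOC)c(C=O)c2c1C(=O)Oc1c(CO[Si](C)(C)C(C)(C)C)c(OCOC)c(C(=O)OC(C)(C)C)c(C(OC)OC)c1O2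
A5 | alternative 2 | iodo diaryl ether: iodine on C6, free hydroxyl on C1' | Cc1cc(OCOC)c(C=O)c(Oc2c(O)c(CO[Si](C)(C)C(C)(C)C)c(OCOC)c(C(=O)OC(C)(C)C)c2C(OC)OC)c1I
A6 | alternative 2 | carbon monoxide | [C-]#[O+]
A7 | alternative 3 | protected depsidone with free C3' phenol, C2' benzyloxymethyl, C4' tert-butyl ester, C5' diethyl acetal, C4 dimethyl acetal | Cc1cc(OCOC)c(C(OC)OC)c2c1C(=O)Oc1c(COCc3ccccc3)c(O)c(C(=O)OC(C)(C)C)c(C(OCC)OCC)c1O2
A8 | alternative 3 | silyl ketene acetal diene on the seven-membered enol lactone | Cc1cc(OCOC)c(C(OC)OC)c2OC=C(OC(=O)c12)C(COCc3ccccc3)=C(OC)O[Si](C)(C)C(C)(C)C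
A9 | alternative 3 | tert-butyl 4,4-diethoxybut-2-ynoate | CCOC(OCC)C#CC(=O)OC(C)(C)C
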